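**Plan**

- Retrosynthesis: the three phenols are unmasked last (benzyl ethers). The acetate comes from the C4 alcohol and that from a C4 ketone. The oxane ring is then cut across, at C2–C3 and at O1–C6.
- Enabling feature: in the oxane ring, O1–C2(aryl) is a masked aryl aldehyde C=O and C3–C4(O)–C5–C6 is a masked 2-silyloxybuta-1,3-diene. The 4-oxygenated oxane is therefore the retron of an oxa-Diels–Alder reaction.
- Forward: the diene is made from hydroferulic acid (benzylation, half-reduction, Wittig olefination, enol silylation) and the aldehyde from 5-hydroxyvanillin (benzylation). The cycloaddition joins the two halves and forms the only new ring. Reduction, acetylation and hydrogenolysis follow.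
- Stereochemistry: C2 comes from the chiral chromium catalyst, C6 from the endo transition state (2,6-cis), and C4 from equatorial hydride attack on the chair ketone (axial oxygen, trans to both ring substituents).

Key step: step 6

Assumption: CrCl(L) (L = the doubly deprotonated tridentate Schiff base from (1S,2R)-1-amino-2-indanol and 3-(1-adamantyl)-2-hydroxy-5-methylbenzaldehyde) is taken to direct the diene to the Si face of the aldehyde, as the usual model for this catalyst family predicts; compounds 1, 4 and 7 are taken as commercial.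

**Route**

Step 1
Reactants: 1 3-(4-hydroxy-3-methoxyphenyl)propanoic acid (hydroferulic acid)
Product: 2 benzyl 3-[4-(benzyloxy)-3-methoxyphenyl]propanoate
Conditions: BnBr (2.4 equiv), K2CO3 (3 equiv), DMF, 60 °C
Reagents that add atoms: benzyl bromide, BrCc1ccccc1
Why: Phenoxide and carboxylate are both alkylated by benzyl bromide (Williamson etherification and carboxylate O-alkylation), so one operation masks the phenol and gives an ester suited to half-reduction.

Step 2
Reactants: 2 benzyl 3-[4-(benzyloxy)-3-methoxyphenyl]propanoate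
Product: 3 3-[4-(benzyloxy)-3-methoxyphenyl]propanal
Conditions: i-Bu2AlH (1.1 equiv), CH2Cl2, −78 °C; then aq. KNaC4H4O6 (potassium sodium tartrate)
Reagents that add atoms: none
Why: Partial reduction of an ester with i-Bu2AlH at low temperature should stop at the aluminium hemiacetal, which releases the aldehyde only on work-up; the aryl benzyl ether is inert.

Step 3
Reactants: 3 3-[4-(benzyloxy)-3-methoxyphenyl]propanal; 4 1-(triphenylphosphoranylidene)propan-2-one
Product: 5 (3E)-6-[4-(benzyloxy)-3-methoxyphenyl]hex-3-en-2-one
Conditions: toluene, 90 °C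
Reagents that add atoms: none
Why: Wittig olefination of an aliphatic aldehyde with a stabilised acyl ylide should give the (E)-enone, the geometry that later fixes the C6 configuration relative to C2.

Step 4
Reactants: 5 (3E)-6-[4-(benzyloxy)-3-methoxyphenyl]hex-3-en-2-one
Product: 6 triethyl({(3E)-6-[4-(benzyloxy)-3-methoxyphenyl]hexa-1,3-dien-2-yl}oxy)silane
Conditions: Et3SiOTf (1.3 equiv), Et3N (2 equiv), Et2O, 0 °C
Reagents that add atoms: triethylsilyl trifluoromethanesulfonate, CC[Si](CC)(CC)OS(=O)(=O)C(F)(F)F
Why: Soft enolisation of the methyl ketone (O-silylation, then loss of a methyl proton to the amine) should give the cross-conjugated 2-silyloxydiene with the (E)-alkene untouched, a standard silyl enol ether formation from methyl enones.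

Step 5
Reactants: 7 3,4-dihydroxy-5-methoxybenzaldehyde (5-hydroxyvanillin)
Product: 8 3,4-bis(benzyloxy)-5-methoxybenzaldehyde
Conditions: BnBr (2.4 equiv), K2CO3 (3 equiv), DMF, 60 °C
Reagents that add atoms: benzyl bromide, BrCc1ccccc1
Why: Double Williamson etherification of the catechol gives an aldehyde free of acidic protons; its protecting groups can be removed at the end together with the one on the other ring.

Step 6
Reactants: 6 triethyl({(3E)-6-[4-(benzyloxy)-3-methoxyphenyl]hexa-1,3-dien-2-yl}oxy)silane; 8 3,4-bis(benzyloxy)-5-methoxybenzaldehyde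
Product: 10 (2S,6S)-2-[3,4-bis(benzyloxy)-5-methoxyphenyl]-6-{2-[4-(benzyloxy)-3-methoxyphenyl]ethyl}oxan-4-one, via dihydropyran triethylsilyl enol ether 9 (not isolated)
Conditions: CrCl(L) (10 mol %), 4 Å molecular sieves, t-BuOMe (minimum volume), rt; then TFA, CH2Cl2, 0 °C; aq. NaHCO3
Reagents that add atoms: none
Why: The trivalent-chromium Lewis acid CrCl(L) binds the aldehyde oxygen of 8 anti to the aryl group, and the electron-rich diene 6 adds in a concerted, asynchronous [4+2] cycloaddition (oxa-Diels–Alder) in which C1 of the diene bonds to the carbonyl carbon and the carbonyl oxygen bonds to C4 of the diene; mild acid then converts enol ether 9 into ketone 10 without touching the two new stereocentres. The closest known reaction type is the catalytic asymmetric hetero-Diels–Alder reaction of aldehydes with 4-substituted 2-silyloxybuta-1,3-dienes under tridentate Schiff-base chromium catalysis. The oxane ring is closed by this single intermolecular [4+2] cycloaddition, not by a stepwise ring closure. C2 is set by the catalyst, which is expected to shield the Re face of the bound aldehyde so that the diene adds to the Si face (2S); C6 is set relative to C2 by the endo transition state of the (E)-diene, which places the aryl and arylethyl groups cis (6S). The step needs regioselectivity, which the silyloxy group secures by making C1 the nucleophilic diene terminus; endo selectivity, which the bulky Lewis acid secures by sitting exo; and enough dienophile reactivity, which is helped because the central 4-benzyloxy group of 8 is twisted out of conjugation by its two ortho neighbours.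

Step 7
Reactants: 10 (2S,6S)-2-[3,4-bis(benzyloxy)-5-methoxyphenyl]-6-{2-[4-(benzyloxy)-3-methoxyphenyl]ethyl}oxan-4-one
Product: 11 (2S,4S,6S)-2-[3,4-bis(benzyloxy)-5-methoxyphenyl]-6-{2-[4-(benzyloxy)-3-methoxyphenyl]ethyl}oxan-4-ol (hydroxyl axial, trans to both ring substituents)
Conditions: Li[HB(s-Bu)3] (1.3 equiv), THF, −78 °C; then H2O
Reagents that add atoms: none
Why: In this diastereoselective ketone reduction the hindered trialkylborohydride should approach the chair ketone (C2 and C6 substituents equatorial) along the equatorial trajectory, away from the axial hydrogens at C2 and C6, and so give the axial (4S) alcohol.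

Step 8
Reactants: 11 (2S,4S,6S)-2-[3,4-bis(benzyloxy)-5-methoxyphenyl]-6-{2-[4-(benzyloxy)-3-methoxyphenyl]ethyl}oxan-4-ol
Product: 12 (2S,4S,6S)-2-[3,4-bis(benzyloxy)-5-methoxyphenyl]-6-{2-[4-(benzyloxy)-3-methoxyphenyl]ethyl}oxan-4-yl acetate
Conditions: Ac2O, pyridine, DMAP (cat.), CH2Cl2, rt
Reagents that add atoms: acetic anhydride, CC(=O)OC(C)=O
Why: Nucleophile-catalysed acylation of the only free hydroxyl proceeds at oxygen with retention at C4, and placing it before phenol unmasking ensures that only the secondary alcohol is acetylated.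

Step 9
Reactants: 12 (2S,4S,6S)-2-[3,4-bis(benzyloxy)-5-methoxyphenyl]-6-{2-[4-(benzyloxy)-3-methoxyphenyl]ethyl}oxan-4-yl acetate
Product: 13 (2S,4S,6S)-2-(3,4-dihydroxy-5-methoxyphenyl)-6-[2-(4-hydroxy-3-methoxyphenyl)ethyl]oxan-4-yl acetate (CNP0143286.2)
Conditions: H2 (1 atm), 10% Pd/C, EtOAc, rt, stopped after uptake of three equivalents
Reagents that add atoms: none
Why: Catalytic hydrogenolysis should cleave the three aryl benzyl ethers much faster than the cyclic benzylic C2–O bond, and it leaves the acetate, the methyl ethers and all three stereocentres untouched.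

**Compound list**

1 | 3-(4-hydroxy-3-methoxyphenyl)propanoic acid | COc1cc(CCC(=O)O)ccc1O | starting material
2 | benzyl 3-[4-(benzyloxy)-3-methoxyphenyl]propanoate | COc1cc(CCC(=O)OCc2ccccc2)ccc1OCc1ccccc1 | intermediate
3 | 3-[4-(benzyloxy)-3-methoxyphenyl]propanal | COc1cc(CCC=O)ccc1OCc1ccccc1 | intermediate
4 | 1-(triphenylphosphoranylidene)propan-2-one | CC(=O)C=P(c1ccccc1)(c1ccccc1)c1ccccc1 | starting material
5 | (3E)-6-[4-(benzyloxy)-3-methoxyphenyl]hex-3-en-2-one | COc1cc(CC/C=C/C(C)=O)ccc1OCc1ccccc1 | intermediate
6 | triethyl({(3E)-6-[4-(benzyloxy)-3-methoxyphenyl]hexa-1,3-dien-2-yl}oxy)silane | COc1cc(CC/C=C/C(=C)O[Si](CC)(CC)CC)ccc1OCc1ccccc1 | intermediate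
7 | 3,4-dihydroxy-5-methoxybenzaldehyde | COc1cc(C=O)cc(O)c1O | starting material
8 | 3,4-bis(benzyloxy)-5-methoxybenzaldehyde | COc1cc(C=O)cc(OCc2ccccc2)c1OCc1ccccc1 | intermediate
9 | triethyl({(2S,6S)-2-[3,4-bis(benzyloxy)-5-methoxyphenyl]-6-{2-[4-(benzyloxy)-3-methoxyphenyl]ethyl}-3,6-dihydro-2H-pyran-4-yl}oxy)silane | COc1cc(CC[C@H]2C=C(O[Si](CC)(CC)CC)C[C@@H](c3cc(OCc4ccccc4)c(OCc4ccccc4)c(OC)c3)O2)ccc1OCc1ccccc1 | intermediate
10 | (2S,6S)-2-[3,4-bis(benzyloxy)-5-methoxyphenyl]-6-{2-[4-(benzyloxy)-3-methoxyphenyl]ethyl}oxan-4-one | COc1cc(CC[C@H]2CC(=O)C[C@@H](c3cc(OCc4ccccc4)c(OCc4ccccc4)c(OC)c3)O2)ccc1OCc1ccccc1 | intermediate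
11 | (2S,4S,6S)-2-[3,4-bis(benzyloxy)-5-methoxyphenyl]-6-{2-[4-(benzyloxy)-3-methoxyphenyl]ethyl}oxan-4-ol | COc1cc(CC[C@H]2C[C@H](O)C[C@@H](c3cc(OCc4ccccc4)c(OCc4ccccc4)c(OC)c3)O2)ccc1OCc1ccccc1 | intermediate
12 | (2S,4S,6S)-2-[3,4-bis(benzyloxy)-5-methoxyphenyl]-6-{2-[4-(benzyloxy)-3-methoxyphenyl]ethyl}oxan-4-yl acetate | COc1cc(CC[C@H]2C[C@H](OC(C)=O)C[C@@H](c3cc(OCc4ccccc4)c(OCc4ccccc4)c(OC)c3)O2)ccc1OCc1ccccc1 | intermediate
13 | (2S,4S,6S)-2-(3,4-dihydroxy-5-methoxyphenyl)-6-[2-(4-hydroxy-3-methoxyphenyl)ethyl]oxan-4-yl acetate | COc1cc(CC[C@H]2C[C@H](OC(C)=O)C[C@@H](c3cc(O)c(O)c(OC)c3)O2)ccc1O | target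

**Step count and risks**

Total step count: 9. Longest linear sequence: 8 steps (steps 1, 2, 3, 4, 6, 7, 8, 9); step 5 is a one-step branch.

The three steps most likely to fail:

Step 6. The cycloaddition may be sluggish with the electron-rich aryl aldehyde, the diene may hydrolyse before it reacts, or enantiofacial control may be insufficient. The fallback sets out from enone 5 and aldehyde 8 and comes back to the route at ketone 10, making the two bonds in two operations instead of one. Enone 5 is enolised at its methyl group with (+)-Ipc2BCl and Et3N in Et2O at 0 °C, the Ipc2BCl antipode expected by the usual model for methyl ketones to direct the enolate to the Si face of the aldehyde. Aldehyde 8 is added at −78 °C, and oxidative work-up (H2O2, pH 7 buffer) of this boron-mediated asymmetric aldol reaction should give (1S,4E)-1-[3,4-bis(benzyloxy)-5-methoxyphenyl]-7-[4-(benzyloxy)-3-methoxyphenyl]-1-hydroxyhept-4-en-3-one F1. Acid-catalysed 6-endo-trig oxa-Michael cyclisation of this hydroxy enone (Amberlyst-15, CH2Cl2, rt) under thermodynamic control should then place both ring substituents equatorial and give the 2,6-cis ketone 10.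

Step 9. Over-reduction may occur: hydrogenolysis of the ring benzylic C2–O bond could compete with O-debenzylation and open the oxane. The fallback sets out from acetate 12 and comes back to the route at target 13 by a non-reductive, Lewis-acid debenzylation. BCl3 with pentamethylbenzene as cation scavenger in CH2Cl2 at −78 °C should transfer the three benzyl groups to the scavenger by Friedel–Crafts alkylation, while the acetate and the methyl ethers are expected to survive at this temperature. This fallback makes no compound outside the list (F0).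

Step 7. Facial selectivity in hydride delivery may be poor, or the basic borohydride may trigger retro-oxa-Michael opening of the β-alkoxy ketone. The fallback sets out from ketone 10 and comes back to the route at acetate 12, bypassing alcohol 11. NaBH4 in MeOH at −20 °C should attack axially and give the all-cis, equatorial alcohol (2S,4R,6S)-2-[3,4-bis(benzyloxy)-5-methoxyphenyl]-6-{2-[4-(benzyloxy)-3-methoxyphenyl]ethyl}oxan-4-ol F2. A Mitsunobu reaction of this alcohol with acetic acid (PPh3, DIAD, toluene, 0 °C to rt) should invert C4 and install the axial acetate in one operation, giving 12.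

**Further compounds**

F1 | step 6 | (1S,4E)-1-[3,4-bis(benzyloxy)-5-methoxyphenyl]-7-[4-(benzyloxy)-3-methoxyphenyl]-1-hydroxyhept-4-en-3-one | COc1cc(CC/C=C/C(=O)C[C@H](O)c2cc(OCc3ccccc3)c(OCc3ccccc3)c(OC)c2)ccc1OCc1ccccc1
F0 | step 9 | none | none
F2 | step 7 | (2S,4R,6S)-2-[3,4-bis(benzyloxy)-5-methoxyphenyl]-6-{2-[4-(benzyloxy)-3-methoxyphenyl]ethyl}oxan-4-ol | COc1cc(CC[C@H]2C[C@@H](O)C[C@@H](c3cc(OCc4ccccc4)c(OCc4ccccc4)c(OC)c3)O2)ccc1OCc1ccccc1
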